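**Retrosynthetic overview**

- The target is read with benzofuran numbering as the trans (2S,3S) 2,3-diaryl-2,3-dihydrobenzofuran. The three MOM ethers and then the three aryl esters come off last, after the C6–styryl bond is made by Heck coupling of a C6 bromide with 4-acetoxy-3-methoxystyrene.
- The dihydrofuran ring is the only ring built. It is cut at C2–C3 and O1–C2: the atoms O1–C7a–C3a–C3 are treated as a latent ortho-quinone methide of the resorcinol ring A, and C2, which carries the 2,4-dioxygenated aryl group, as a single benzylidene carbon inserted between C3 and O1 by a chiral benzyl sulfonium ylide ([4+1]), which sets both stereocenters.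
- The quinone methide precursor is an ortho-hydroxybenzhydryl sulfone, made by Grignard addition of the 3,5-bis(MOM-oxy)phenyl unit to 4-bromo-2-hydroxy-6-(MOM-oxy)benzaldehyde and carbinol-to-sulfinate exchange. The second ring A oxygen (later C4–OH) is carried as a MOM ether so that the quinone methide stays neutral and only one phenoxide can close the ring.
- The ylide precursor is the sulfonium salt from 2,4-bis(pivaloyloxy)benzyl bromide and (2S,5S)-2,5-dimethylthiolane, the latter from (2R,5R)-hexane-2,5-diol by double inversion.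

Key step: step 11

Assumption: the thiolane ylide is taken to meet the quinone methide carbon on the same face as it meets an aldehyde carbon in epoxidation; on this model the (2S,5S)-thiolane, not its (2R,5R) antipode, leads to the (2S,3S) ring, because at C2 the aryl group ranks above C3, the reverse of the ranking at a stilbene oxide carbon.

**Route**

Step 1
Reactants: 1 5-bromoresorcinol
Product: 2 1-bromo-3,5-bis(methoxymethoxy)benzene
Conditions: MOMCl (2.5 equiv), iPr2NEt, CH2Cl2, 0 °C → rt
Reagents that add atoms: chloromethyl methyl ether (MOMCl), COCCl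
Why: O-alkylation of both phenols with the chloromethyl ether (MOM ether formation) gives a bromide whose protecting groups tolerate magnesium insertion and the later basic steps.

Step 2
Reactants: 3 4-bromo-2,6-dimethoxybenzaldehyde
Product: 4 4-bromo-2,6-dihydroxybenzaldehyde
Conditions: BBr3 (3 equiv), CH2Cl2, −78 °C → rt; then H2O
Reagents that add atoms: none
Why: Lewis-acid cleavage of aryl methyl ethers (BBr3 demethylation), helped by chelation of boron between each ortho oxygen and the formyl oxygen, should free both phenols and leave the aryl bromide alone.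

Step 3
Reactants: 4 4-bromo-2,6-dihydroxybenzaldehyde
Product: 5 4-bromo-2-hydroxy-6-(methoxymethoxy)benzaldehyde
Conditions: MOMCl (1.05 equiv), iPr2NEt (1.2 equiv), CH2Cl2, 0 °C
Reagents that add atoms: chloromethyl methyl ether (MOMCl), COCCl
Why: Mono-etherification (MOM protection) should stop after one alkylation, because the remaining hydroxyl is then held in a strong hydrogen bond to the formyl oxygen and reacts much more slowly.

Step 4
Reactants: 2 1-bromo-3,5-bis(methoxymethoxy)benzene; 5 4-bromo-2-hydroxy-6-(methoxymethoxy)benzaldehyde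
Product: 7 rac-[4-bromo-2-hydroxy-6-(methoxymethoxy)phenyl][3,5-bis(methoxymethoxy)phenyl]methanol, via arylmagnesium bromide 6 (not isolated)
Conditions: 2 (2.5 equiv), Mg, I2 (cat.), THF, 50 °C; then 5 (1 equiv), THF, 0 °C → rt; sat. aq. NH4Cl
Reagents that add atoms: none
Why: Grignard formation and 1,2-addition to the aldehyde: one equivalent of 6 deprotonates the phenol, a second adds to the magnesium-chelated formyl group, and the carbinol centre forms as a racemate, which does not matter because this carbon becomes planar in step 11.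

Step 5
Reactants: 7 rac-[4-bromo-2-hydroxy-6-(methoxymethoxy)phenyl][3,5-bis(methoxymethoxy)phenyl]methanol
Product: 8 rac-5-bromo-2-{[3,5-bis(methoxymethoxy)phenyl](4-methylbenzenesulfonyl)methyl}-3-(methoxymethoxy)phenol
Conditions: p-TolSO2H (2 equiv), MgSO4, CH2Cl2, rt
Reagents that add atoms: 4-methylbenzenesulfinic acid, Cc1ccc(S(=O)O)cc1
Why: The doubly benzylic carbinol flanked by two ortho oxygens ionises under the weak acid and the cation is captured at sulfur by the sulfinate (SN1 carbinol-to-sulfone exchange, the usual entry to 2-(1-tosylalkyl)phenols), giving a racemic centre that is erased in step 11.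

Step 6
Reactants: 9 (2R,5R)-hexane-2,5-diol
Product: 10 (2R,5R)-hexane-2,5-diyl dimethanesulfonate
Conditions: MsCl (2.4 equiv), Et3N, CH2Cl2, −20 → 0 °C
Reagents that add atoms: methanesulfonyl chloride, CS(=O)(=O)Cl
Why: Mesylate formation takes place at oxygen, so both stereocenters are kept while the hydroxyls become leaving groups.

Step 7
Reactants: 10 (2R,5R)-hexane-2,5-diyl dimethanesulfonate
Product: 12 (2S,5S)-2,5-dimethylthiolane, via thiolate mesylate 11 (not isolated)
Conditions: Na2S·9H2O, DMSO, rt → 40 °C; distillation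
Reagents that add atoms: sodium sulfide, [Na+].[Na+].[S-2]
Why: Two successive SN2 displacements by sulfur, the second a 5-exo-tet ring closure, invert both carbinol carbons and so turn the (2R,5R)-dimesylate into the (2S,5S)-thiolane.

Step 8
Reactants: 13 4-methylresorcinol (4-methylbenzene-1,3-diol)
Product: 14 4-methyl-1,3-phenylene bis(2,2-dimethylpropanoate)
Conditions: PivCl (2.4 equiv), Et3N, DMAP (cat.), CH2Cl2, 0 °C → rt
Reagents that add atoms: pivaloyl chloride, CC(C)(C)C(=O)Cl
Why: Acylation of both phenols by the acid chloride under nucleophilic catalysis (esterification) gives the hindered pivalates.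

Step 9
Reactants: 14 4-methyl-1,3-phenylene bis(2,2-dimethylpropanoate)
Product: 15 4-(bromomethyl)-1,3-phenylene bis(2,2-dimethylpropanoate)
Conditions: NBS (1.05 equiv), AIBN (cat.), PhCF3, 80 °C
Reagents that add atoms: N-bromosuccinimide, O=C1CCC(=O)N1Br
Why: Wohl–Ziegler bromination selects the benzylic C–H bonds, since the tert-butyl groups offer only strong primary C–H bonds and the two acyloxy groups damp electrophilic bromination of the ring.

Step 10
Reactants: 15 4-(bromomethyl)-1,3-phenylene bis(2,2-dimethylpropanoate); 12 (2S,5S)-2,5-dimethylthiolane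
Product: 16 (2S,5S)-1-{[2,4-bis(2,2-dimethylpropanoyloxy)phenyl]methyl}-2,5-dimethylthiolan-1-ium tetrafluoroborate
Conditions: 12 (1.5 equiv), NaBF4 (4 equiv), CH2Cl2/H2O (1:1), rt, 48 h
Reagents that add atoms: sodium tetrafluoroborate, [Na+].F[B-](F)(F)F
Why: SN2 S-alkylation of the sulfide by the benzylic bromide, with bromide washed into the aqueous phase in exchange for tetrafluoroborate so that dealkylation cannot reverse it; the two lone pairs of the C2-symmetric thiolane are equivalent, so one salt without a stereocenter at sulfur forms.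

Step 11
Reactants: 8 rac-5-bromo-2-{[3,5-bis(methoxymethoxy)phenyl](4-methylbenzenesulfonyl)methyl}-3-(methoxymethoxy)phenol; 16 (2S,5S)-1-{[2,4-bis(2,2-dimethylpropanoyloxy)phenyl]methyl}-2,5-dimethylthiolan-1-ium tetrafluoroborate
Product: 20 4-[(2S,3S)-6-bromo-3-[3,5-bis(methoxymethoxy)phenyl]-4-(methoxymethoxy)-2,3-dihydro-1-benzofuran-2-yl]-1,3-phenylene bis(2,2-dimethylpropanoate), via ortho-quinone methide 17 (not isolated), via sulfonium ylide 18 (not isolated), via phenoxide betaine 19 (not isolated)
Conditions: 8 (1 equiv), 16 (1.2 equiv), Cs2CO3 (3 equiv), 4 Å MS, CH2Cl2, −20 °C → rt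
Reagents that add atoms: none
Why: Proposed new method: Cs2CO3 turns the phenol of 8 into a phenoxide that expels sulfinate by 1,4-elimination to give quinone methide 17 and in parallel deprotonates 16 to ylide 18; the ylide carbon adds to the exocyclic carbon of 17 (Michael-type addition that restores the aromaticity of ring A) to give phenoxide betaine 19, and the phenoxide then displaces the thiolane at the benzylic carbon with inversion, a 5-exo-tet closure that forms the dihydrofuran ring through the new C2–C3 and O1–C2 bonds. The closest known reactions are the base-mediated [4+1] annulation of sulfone-derived ortho-quinone methides with achiral sulfonium ylides, which gives trans-2,3-dihydrobenzofurans, and the asymmetric epoxidation of aldehydes by benzyl ylides of 2,5-dimethylthiolane; the extension is to let the chiral benzyl ylide meet a quinone methide. C2 is controlled by the C2-symmetric thiolane: the aryl group of the ylide should point away from the ring and the methyl group on the same side as the ylide carbon should block one face, so that the carbon–carbon bond forms on the open face and the inverting closure then gives (2S) from the (2S,5S)-thiolane. C3 is set relative to C2 in the addition, which rearomatisation should make irreversible: the two aryl groups stay apart in the open transition state, and the betaine so formed can only close to the trans ring, so (2S,3S) is expected. The step needs the ylide to win over ester cleavage and self-condensation, and the substrates are built for that: the pivalates are too hindered for ready acyl transfer and stop the benzyl sulfonium from ionising, the MOM ether on the second ring A oxygen keeps the quinone methide neutral and electrophilic and leaves a single phenoxide for ring closure, and the bromide at C6 is inert.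

Step 12
Reactants: 20 4-[(2S,3S)-6-bromo-3-[3,5-bis(methoxymethoxy)phenyl]-4-(methoxymethoxy)-2,3-dihydro-1-benzofuran-2-yl]-1,3-phenylene bis(2,2-dimethylpropanoate); 21 4-acetoxy-3-methoxystyrene (4-ethenyl-2-methoxyphenyl acetate)
Product: 22 4-[(2S,3S)-6-[(E)-2-(4-acetoxy-3-methoxyphenyl)ethenyl]-3-[3,5-bis(methoxymethoxy)phenyl]-4-(methoxymethoxy)-2,3-dihydro-1-benzofuran-2-yl]-1,3-phenylene bis(2,2-dimethylpropanoate)
Conditions: 21 (1.5 equiv), Pd[P(t-Bu)3]2 (5 mol%), Cy2NMe (1.5 equiv), 1,4-dioxane, 60 °C
Reagents that add atoms: none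
Why: Mizoroki–Heck reaction: zerovalent palladium inserts into the unhindered C6–Br bond, syn carbopalladation at the terminal carbon of the styrene and syn β-hydride elimination give the (E)-stilbene, and C2 and C3 take no part.

Step 13
Reactants: 22 4-[(2S,3S)-6-[(E)-2-(4-acetoxy-3-methoxyphenyl)ethenyl]-3-[3,5-bis(methoxymethoxy)phenyl]-4-(methoxymethoxy)-2,3-dihydro-1-benzofuran-2-yl]-1,3-phenylene bis(2,2-dimethylpropanoate)
Product: 23 4-[(2S,3S)-6-[(E)-2-(4-acetoxy-3-methoxyphenyl)ethenyl]-3-(3,5-dihydroxyphenyl)-4-hydroxy-2,3-dihydro-1-benzofuran-2-yl]-1,3-phenylene bis(2,2-dimethylpropanoate)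
Conditions: ZnBr2 (3 equiv), n-PrSH (6 equiv), CH2Cl2, 0 °C → rt
Reagents that add atoms: none
Why: Lewis-acid acetal cleavage, in which ZnBr2 activates each MOM acetal and the thiol captures the methoxymethyl cation, should free the three phenols quickly while the aryl esters stay, and with the C2 aryl group still acylated the benzylic C2–O1 bond should not ionise.

Step 14
Reactants: 23 4-[(2S,3S)-6-[(E)-2-(4-acetoxy-3-methoxyphenyl)ethenyl]-3-(3,5-dihydroxyphenyl)-4-hydroxy-2,3-dihydro-1-benzofuran-2-yl]-1,3-phenylene bis(2,2-dimethylpropanoate)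
Product: 24 4-[(2S,3S)-3-(3,5-dihydroxyphenyl)-4-hydroxy-6-[(E)-2-(4-hydroxy-3-methoxyphenyl)ethenyl]-2,3-dihydro-1-benzofuran-2-yl]benzene-1,3-diol (CNP0136479.1)
Conditions: K2CO3 (6 equiv), degassed MeOH, rt → 40 °C, Ar, dark; aq. NH4Cl
Reagents that add atoms: none
Why: Base-mediated methanolysis (transesterification) of the aryl acetate and the two aryl pivalates should liberate the last three phenols without touching the stilbene or the C–H bonds at C2 and C3, so the trans (2S,3S) ring is carried through unchanged.

**Compound list**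

1 | 5-bromoresorcinol (5-bromobenzene-1,3-diol) | Oc1cc(O)cc(Br)c1 | starting material
2 | 1-bromo-3,5-bis(methoxymethoxy)benzene | COCOc1cc(Br)cc(OCOC)c1 | intermediate
3 | 4-bromo-2,6-dimethoxybenzaldehyde | COc1cc(Br)cc(OC)c1C=O | starting material
4 | 4-bromo-2,6-dihydroxybenzaldehyde | O=Cc1c(O)cc(Br)cc1O | intermediate
5 | 4-bromo-2-hydroxy-6-(methoxymethoxy)benzaldehyde | COCOc1cc(Br)cc(O)c1C=O | intermediate
6 | [3,5-bis(methoxymethoxy)phenyl]magnesium bromide (not isolated) | COCOc1cc([Mg]Br)cc(OCOC)c1 | intermediate
7 | rac-[4-bromo-2-hydroxy-6-(methoxymethoxy)phenyl][3,5-bis(methoxymethoxy)phenyl]methanol (racemic carbinol carbon) | COCOc1cc(Br)cc(O)c1C(O)c1cc(OCOC)cc(OCOC)c1 | intermediate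
8 | rac-5-bromo-2-{[3,5-bis(methoxymethoxy)phenyl](4-methylbenzenesulfonyl)methyl}-3-(methoxymethoxy)phenol (racemic sulfone carbon) | Cc1ccc(cc1)S(=O)(=O)C(c1c(O)cc(Br)cc1OCOC)c1cc(OCOC)cc(OCOC)c1 | intermediate
9 | (2R,5R)-hexane-2,5-diol | C[C@@H](O)CC[C@@H](C)O | starting material
10 | (2R,5R)-hexane-2,5-diyl dimethanesulfonate | C[C@@H](OS(C)(=O)=O)CC[C@@H](C)OS(C)(=O)=O | intermediate
11 | sodium (2S,5R)-5-(methanesulfonyloxy)hexane-2-thiolate (not isolated) | [Na+].C[C@H]([S-])CC[C@@H](C)OS(C)(=O)=O | intermediate
12 | (2S,5S)-2,5-dimethylthiolane | C[C@H]1CC[C@H](C)S1 | intermediate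
13 | 4-methylresorcinol (4-methylbenzene-1,3-diol) | Cc1ccc(O)cc1O | starting material
14 | 4-methyl-1,3-phenylene bis(2,2-dimethylpropanoate) | Cc1ccc(OC(=O)C(C)(C)C)cc1OC(=O)C(C)(C)C | intermediate
15 | 4-(bromomethyl)-1,3-phenylene bis(2,2-dimethylpropanoate) | BrCc1ccc(OC(=O)C(C)(C)C)cc1OC(=O)C(C)(C)C | intermediate
16 | (2S,5S)-1-{[2,4-bis(2,2-dimethylpropanoyloxy)phenyl]methyl}-2,5-dimethylthiolan-1-ium tetrafluoroborate | C[C@H]1CC[C@H](C)[S+]1Cc1ccc(OC(=O)C(C)(C)C)cc1OC(=O)C(C)(C)C.F[B-](F)(F)F | intermediate
17 | (6Z)-3-bromo-6-[3,5-bis(methoxymethoxy)benzylidene]-5-(methoxymethoxy)cyclohexa-2,4-dien-1-one, the ortho-quinone methide of ring A, drawn with the aryl group on the carbonyl side (not isolated) | O=C1C=C(Br)C=C(OCOC)/C1=C/c2cc(OCOC)cc(OCOC)c2 | intermediate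
18 | [2,4-bis(2,2-dimethylpropanoyloxy)phenyl][(2S,5S)-2,5-dimethylthiolan-1-ium-1-yl]methanide, the sulfonium ylide (not isolated) | C[C@H]1CC[C@H](C)[S+]1[CH-]c1ccc(OC(=O)C(C)(C)C)cc1OC(=O)C(C)(C)C | intermediate
19 | 2-{(1S,2R)-2-[2,4-bis(2,2-dimethylpropanoyloxy)phenyl]-1-[3,5-bis(methoxymethoxy)phenyl]-2-[(2S,5S)-2,5-dimethylthiolan-1-ium-1-yl]ethyl}-5-bromo-3-(methoxymethoxy)phenolate, the betaine (not isolated) | C[C@H]1CC[C@H](C)[S+]1[C@@H](c1ccc(OC(=O)C(C)(C)C)cc1OC(=O)C(C)(C)C)[C@H](c1c([O-])cc(Br)cc1OCOC)c1cc(OCOC)cc(OCOC)c1 | intermediate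
20 | 4-[(2S,3S)-6-bromo-3-[3,5-bis(methoxymethoxy)phenyl]-4-(methoxymethoxy)-2,3-dihydro-1-benzofuran-2-yl]-1,3-phenylene bis(2,2-dimethylpropanoate) | Brc1cc(OCOC)c2c(c1)O[C@H](c1ccc(OC(=O)C(C)(C)C)cc1OC(=O)C(C)(C)C)[C@H]2c1cc(OCOC)cc(OCOC)c1 | intermediate
21 | 4-acetoxy-3-methoxystyrene (4-ethenyl-2-methoxyphenyl acetate) | C=Cc1ccc(OC(C)=O)c(OC)c1 | starting material
22 | 4-[(2S,3S)-6-[(E)-2-(4-acetoxy-3-methoxyphenyl)ethenyl]-3-[3,5-bis(methoxymethoxy)phenyl]-4-(methoxymethoxy)-2,3-dihydro-1-benzofuran-2-yl]-1,3-phenylene bis(2,2-dimethylpropanoate) | CC(=O)Oc1ccc(/C=C/c2cc(OCOC)c3c(c2)O[C@H](c2ccc(OC(=O)C(C)(C)C)cc2OC(=O)C(C)(C)C)[C@H]3c2cc(OCOC)cc(OCOC)c2)cc1OC | intermediate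
23 | 4-[(2S,3S)-6-[(E)-2-(4-acetoxy-3-methoxyphenyl)ethenyl]-3-(3,5-dihydroxyphenyl)-4-hydroxy-2,3-dihydro-1-benzofuran-2-yl]-1,3-phenylene bis(2,2-dimethylpropanoate) | CC(=O)Oc1ccc(/C=C/c2cc(O)c3c(c2)O[C@H](c2ccc(OC(=O)C(C)(C)C)cc2OC(=O)C(C)(C)C)[C@H]3c2cc(O)cc(O)c2)cc1OC | intermediate
24 | 4-[(2S,3S)-3-(3,5-dihydroxyphenyl)-4-hydroxy-6-[(E)-2-(4-hydroxy-3-methoxyphenyl)ethenyl]-2,3-dihydro-1-benzofuran-2-yl]benzene-1,3-diol (CNP0136479.1) | COc1cc(/C=C/c2cc(O)c3c(c2)O[C@H](c2ccc(O)cc2O)[C@H]3c2cc(O)cc(O)c2)ccc1O | target

**Step count**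

Total: 14 steps. Longest linear sequence: 8 steps (steps 2, 3, 4, 5, 11, 12, 13, 14, from compound 3).

**Steps most likely to fail**

1. Step 11 (proposed new method). Facial discrimination at the ylide carbon may be weak, or of the opposite sense, when the electrophile is a quinone methide and not an aldehyde. The ylide may also be diverted by acyl transfer from the ortho pivalate to the ylide carbon, and the quinone methide may be consumed by self-addition before the hindered ylide reaches it. The fallback uses known chemistry and sets out from bromide 15 and sulfone 8. Bromide 15 is alkylated onto thiolane (tetrahydrothiophene) with NaBF4 in CH2Cl2/H2O to give 1-{[2,4-bis(2,2-dimethylpropanoyloxy)phenyl]methyl}thiolan-1-ium tetrafluoroborate F1. Its less hindered ylide is combined with 8 and Cs2CO3 in the established racemic [4+1] annulation of sulfone-derived quinone methides, which should give the racemic trans cycloadduct F2. Preparative HPLC on a chiral stationary phase then separates the enantiomers, and the (2S,3S) enantiomer is compound 20, where the route is rejoined; its configuration would be assigned by comparing the chiroptical data of the final product with those of the natural material.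

2. Step 5. Under acid the ortho MOM ether may be lost, or may bridge to the carbinol oxygen as a cyclic formaldehyde acetal. The benzylic cation may also alkylate the electron-rich rings of a second molecule in competition with capture by sulfinate. The fallback sets out from aldehyde 5 and avoids both acid and carbinol 7. Aldehyde 5 is converted with Boc2O, DMAP (cat.) and iPr2NEt into tert-butyl 5-bromo-2-formyl-3-(methoxymethoxy)phenyl carbonate F3. Grignard reagent 6 is added to F3 at −78 °C in THF in the presence of tetrabutylammonium p-toluenesulfinate, and the mixture is warmed. The Boc group should then migrate to the new alkoxide and the phenoxide should expel tert-butyl carbonate, so that quinone methide 17 arises under basic conditions (the known anionic generation of ortho-quinone methides from O-Boc salicylaldehydes) and is captured by the sulfinate. A buffered quench should give sulfone 8, where the route is rejoined.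

3. Step 13. Cleavage of the hindered MOM ether at C4 may be incomplete, the thiol may add across the stilbene under the Lewis acid, or the benzylic C2–O1 bond may open. The fallback sets out from bromide 20 and moves the acetal cleavage to a stage where neither stilbene nor acetate is present. HCl in MeOH/THF at rt should remove the three MOM ethers, while the C2 aryl group is still acylated, to give 4-[(2S,3S)-6-bromo-3-(3,5-dihydroxyphenyl)-4-hydroxy-2,3-dihydro-1-benzofuran-2-yl]-1,3-phenylene bis(2,2-dimethylpropanoate) F4. Heck coupling of F4 with styrene 21 under the conditions of step 12, which tolerate free phenols, should then give compound 23, where the route is rejoined.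

**Further compounds**

F1 | step 11 | 1-{[2,4-bis(2,2-dimethylpropanoyloxy)phenyl]methyl}thiolan-1-ium tetrafluoroborate | CC(C)(C)C(=O)Oc1ccc(C[S+]2CCCC2)c(OC(=O)C(C)(C)C)c1.F[B-](F)(F)F
F2 | step 11 | racemic trans-4-[6-bromo-3-[3,5-bis(methoxymethoxy)phenyl]-4-(methoxymethoxy)-2,3-dihydro-1-benzofuran-2-yl]-1,3-phenylene bis(2,2-dimethylpropanoate), (2S,3S) and (2R,3R) in equal parts | Brc1cc(OCOC)c2c(c1)O[C@H](c1ccc(OC(=O)C(C)(C)C)cc1OC(=O)C(C)(C)C)[C@H]2c1cc(OCOC)cc(OCOC)c1.Brc1cc(OCOC)c2c(c1)O[C@@H](c1ccc(OC(=O)C(C)(C)C)cc1OC(=O)C(C)(C)C)[C@@H]2c1cc(OCOC)cc(OCOC)c1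
F3 | step 5 | tert-butyl 5-bromo-2-formyl-3-(methoxymethoxy)phenyl carbonate | COCOc1cc(Br)cc(OC(=O)OC(C)(C)C)c1C=O
F4 | step 13 | 4-[(2S,3S)-6-bromo-3-(3,5-dihydroxyphenyl)-4-hydroxy-2,3-dihydro-1-benzofuran-2-yl]-1,3-phenylene bis(2,2-dimethylpropanoate) | Brc1cc(O)c2c(c1)O[C@H](c1ccc(OC(=O)C(C)(C)C)cc1OC(=O)C(C)(C)C)[C@H]2c1cc(O)cc(O)c1
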